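If Q comes from X, a percent of the charge still standing as X can become at best a percent of Q, so the first question for the dusk flask at 8.0 h is how much X is left.

| setting | dusk | autumn | flask |
|---|---|---|---|
| X | 0.20 M | 0.20 M | 0.20 M |
| L | 0.30 mM | 0.15 mM | 0.30 mM |
| temperature | 60 °C | 45 °C | 60 °C |
| remark | the very flask that is asked about, followed so far | run made earlier |  |
| time |  |  | 8.0 h |

- dusk (time / h: Q / %, X / %): 0.250: 11.1, 73.8; 0.667: 24.2, 44.9; 1.33: 34.5, 21.1; 2.00: 39.4, 10.2; 3.00: 41.6, 3.2; 4.00: 42.8, 0.6; 5.00: 43.4, 0.2
- autumn (time / h: Q / %, X / %): 0.500: 5.9, 88.3; 0.833: 9.4, 82.4; 1.33: 13.6, 72.9; 2.00: 19.4, 62.9; 3.00: 25.6, 50.6; 4.00: 30.4, 40.8; 6.00: 37.5, 26.6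

(standard deviation of a reading: 0.3 percentage points)

- alpha: at 8.0 h raise the temperature by 15 K, then wait 4.0 h
- zeta: change nothing and wait 4.0 h more
- beta: at 8.0 h take out 90% of the Q then present, then wait 4.0 h
- epsilon: at 8.0 h add L, 100% of the amount charged, then wait 4.0 h

- Q taken out counts as made
- additions bring no volume worth counting

1. Q, in percent of the X first charged, at 8.0 h
2. which option adds most Q ("none" when 2 percentage points or less is all one gets) (alpha / zeta / beta / epsilon / none)
3. Q present, with what was taken out counted in, in percent of the X first charged, after beta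
4. Q present, with what was taken out counted in, in percent of the X first charged, after epsilon

Take the even split as your zero, with half of the X used becoming Q. The last readings put Q per X used (the selectivity) at 0.435 in dusk, below 0.5, and at 0.511 in autumn, above it. The two runs sit on either side of even, and they part on the clock as well. Read from the 2.00 h reading, dusk's X has a half-life of 0.607 h, and autumn's last reading gives 3.14 h, which is slower. L and temperature both differ, so these runs can't tell you which one did it.

At 6.00 h, autumn has passed 1.91 half-lives and still holds 26.6% of its X, worth 14 percentage points of Q at its share. By 8.0 h, dusk has passed 13.2 half-lives, which by this reckoning leaves 0.011 points. This is the headroom, the part of the charge still X and so the ceiling on what an option can add. It lies far below the margin of 2 points. X fell to 0.2% with Q standing by, so you don't expect taking Q out to free any. You reckon Q at 43.5% and no useful option.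

The forecast says 43.5%, none, 43.5% after beta and 43.5% after epsilon, because “With no X left, heating, adding L, removing Q or waiting can produce essentially nothing”. The flask gives 43.3%, none, 43.3% and 43.3%.

    X + L → L + Q (k = 0.513 M⁻¹ s⁻¹, Ea = 46.0 kJ mol⁻¹)
    X → J (k = 1.83 × 10⁻⁴ s⁻¹, Ea = 106 kJ mol⁻¹)
    X + L → E (k = 3.15 × 10⁻⁴ M⁻¹ s⁻¹, Ea = 75.0 kJ mol⁻¹)
    (constants at 60 °C)

Epsilon's gain of 0.0074 points is the largest and stays inside the headroom of 0.011 points. Repeat the flask at 35 °C and the same reckoning reads differently: at 8.00 h it holds 26.9% of its X, a headroom of 27 points, well above the margin. It has made 60.1% of Q so far, a share of 0.822 of the X used, and at that share its headroom is worth 22 points of Q.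

The numbers in the tables come from a simulation for substances that don't exist; noise was put on by code.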